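## Retrosynthetic overview

- The orsellinate ester is cut at the aryl–C(=O) bond: a 3,5-bis(methoxymethoxy)aryne, methylmagnesium bromide and a cyclic carbonate of the C7/C8 diol are joined in one pot, which places CH3 and C(=O)O on neighbouring ring carbons and opens the carbonate to the 8-O-ester with free 7-OH.
- Enabling feature: O7 (tertiary) and O8 (secondary) sit cis on the six-membered carbocycle and can share one carbonyl carbon as a five-membered carbonate, and on the benzene ring the ester carbon lies between C–CH3 and C–O, the pattern a 3-alkoxyaryne delivers.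
- The carbonate partner is kept free of other electrophilic carbonyls: C6 is a dimethyl ketal, C1 a methyl enol ether, C4a carries Br.
- It comes from 4-methoxy-3-methylphenol by bromination, oxidative dearomatisation, CBS reduction, anti-dihydroxylation, re-oxidation and methoxymethylenation.
- Ring order: carbocycle (dearomatised arene), temporary dioxolanone, orsellinate substitution pattern (key step), then side chain by Sonogashira coupling and the pyran ring last, before global acid deprotection.

Key step: step 10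

Remark: the exocyclic methoxymethylidene double bond from the Wittig step is expected as an E/Z mixture and is written without configuration, because both isomers converge in the pyran closure.

## Route

Step 1
Reactants: 1 4-methoxy-3-methylphenol
Product: 2 2-bromo-4-methoxy-5-methylphenol
Conditions: NBS (1.0 equiv), MeCN, 0 °C
Reagents that add atoms: N-bromosuccinimide, O=C1CCC(=O)N1Br
Why: Electrophilic aromatic bromination should go ortho to the free OH (para is blocked by OMe), at the less hindered ortho carbon, which is also para to CH3.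

Step 2
Reactants: 2 2-bromo-4-methoxy-5-methylphenol
Product: 3 2-bromo-4,4-dimethoxy-5-methylcyclohexa-2,5-dien-1-one
Conditions: PhI(OAc)2 (1.1 equiv), MeOH, 0 °C
Reagents that add atoms: methanol, CO
Why: Hypervalent-iodine oxidative dearomatisation of a p-methoxyphenol in methanol gives the p-quinone monoketal, which stores the later C6 ketone as a dimethyl ketal and leaves the later C8a carbon as the only carbonyl.

Step 3
Reactants: 3 2-bromo-4,4-dimethoxy-5-methylcyclohexa-2,5-dien-1-one
Product: 4 (1R)-2-bromo-4,4-dimethoxy-5-methylcyclohexa-2,5-dien-1-ol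
Conditions: (S)-Me-CBS oxazaborolidine (0.2 equiv), catecholborane (1.5 equiv), toluene, −78 °C; aq. NaHCO3 work-up
Reagents that add atoms: none
Why: Corey–Bakshi–Shibata 1,2-reduction of an α-bromo enone, with the bromine-bearing vinyl flank as the large group, should give the (R)-carbinol, a temporary stereocentre that steers step 4.

Step 4
Reactants: 4 (1R)-2-bromo-4,4-dimethoxy-5-methylcyclohexa-2,5-dien-1-ol
Product: 5 (1R,2R,3R)-4-bromo-6,6-dimethoxy-1-methylcyclohex-4-ene-1,2,3-triol
Conditions: OsO4 (2 mol %), NMO (1.5 equiv), NaHCO3, acetone/H2O (9:1), 0 °C → rt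
Reagents that add atoms: osmium tetroxide, O=[Os](=O)(=O)=O; N-methylmorpholine N-oxide, C[N+]1([O-])CCOCC1; water, O
Why: Catalytic OsO4 syn-dihydroxylation (Upjohn conditions) should attack the electron-richer methyl-substituted alkene rather than the bromoalkene, anti to the allylic hydroxyl as is usual for cyclic allylic alcohols, which sets the later C7 and C8 centres as a cis-diol.

Step 5
Reactants: 5 (1R,2R,3R)-4-bromo-6,6-dimethoxy-1-methylcyclohex-4-ene-1,2,3-triol
Product: 6 (5R,6S)-2-bromo-5,6-dihydroxy-4,4-dimethoxy-5-methylcyclohex-2-en-1-one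
Conditions: activated MnO2 (15 equiv), CH2Cl2, rt
Reagents that add atoms: none
Why: Chemoselective MnO2 oxidation of the allylic secondary alcohol (the other secondary and the tertiary OH are not allylic) removes the relay stereocentre and restores the enone carbonyl for olefination.

Step 6
Reactants: 6 (5R,6S)-2-bromo-5,6-dihydroxy-4,4-dimethoxy-5-methylcyclohex-2-en-1-one
Product: 7 (5R,6S)-2-bromo-4,4-dimethoxy-5-methyl-5,6-bis(trimethylsilyloxy)cyclohex-2-en-1-one
Conditions: 1-(trimethylsilyl)imidazole (3 equiv), CH2Cl2, rt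
Reagents that add atoms: 1-(trimethylsilyl)imidazole, C[Si](C)(C)n1ccnc1
Why: Neutral O-silylation caps both hydroxyls so that no alkoxide (retro-aldol, ketol shift) can form under the basic conditions of step 7, and it does not enolise the α-oxygenated ketone.

Step 7
Reactants: 7 (5R,6S)-2-bromo-4,4-dimethoxy-5-methyl-5,6-bis(trimethylsilyloxy)cyclohex-2-en-1-one
Product: 9 (1R,2R)-4-bromo-6,6-dimethoxy-3-(methoxymethylidene)-1-methylcyclohex-4-ene-1,2-diol, via bis(trimethylsilyl) ether 8 (not isolated)
Conditions: Ph3P(Cl)CH2OMe (2.0 equiv), KHMDS (1.9 equiv), THF, −78 → 0 °C; then K2CO3 (cat.), MeOH, rt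
Reagents that add atoms: (methoxymethyl)triphenylphosphonium chloride, COC[P+](c1ccccc1)(c1ccccc1)c1ccccc1.[Cl-]
Why: Wittig methoxymethylenation of the enone carbonyl brings in C1 of the later pyran as an exocyclic methyl enol ether, and mild methanolysis of the silyl ethers frees the cis-diol.

Step 8
Reactants: 9 (1R,2R)-4-bromo-6,6-dimethoxy-3-(methoxymethylidene)-1-methylcyclohex-4-ene-1,2-diol
Product: 10 (3aR,7aR)-6-bromo-4,4-dimethoxy-7-(methoxymethylidene)-3a-methyl-3a,4,7,7a-tetrahydro-2H-1,3-benzodioxol-2-one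
Conditions: CDI (1.5 equiv), DMAP (cat.), CH2Cl2, rt
Reagents that add atoms: 1,1'-carbonyldiimidazole, O=C(n1ccnc1)n1ccnc1
Why: Carbonylation of the cis-1,2-diol with CDI closes the cis-fused 1,3-dioxolan-2-one, a temporary ring that protects both oxygens and already holds the carbonyl carbon of the later ester.

Step 9
Reactants: 11 5-fluorobenzene-1,3-diol
Product: 12 1-fluoro-3,5-bis(methoxymethoxy)benzene
Conditions: MOMCl (2.5 equiv), i-Pr2NEt (3 equiv), CH2Cl2, 0 °C → rt
Reagents that add atoms: chloromethyl methyl ether, COCCl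
Why: Williamson-type O-alkylation gives the bis-MOM ether, whose acetal oxygens direct the metalation and the aryne addition and are removed by acid at the end.

Step 10
Reactants: 12 1-fluoro-3,5-bis(methoxymethoxy)benzene; 10 (3aR,7aR)-6-bromo-4,4-dimethoxy-7-(methoxymethylidene)-3a-methyl-3a,4,7,7a-tetrahydro-2H-1,3-benzodioxol-2-one
Product: 16 (1R,6R)-3-bromo-6-hydroxy-5,5-dimethoxy-2-(methoxymethylidene)-6-methylcyclohex-3-en-1-yl 2,4-bis(methoxymethoxy)-6-methylbenzoate, via aryllithium 13 (not isolated), via aryne 14 (not isolated), via arylmagnesium bromide 15 (not isolated)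
Conditions: 12 (1.5 equiv), n-BuLi (1.45 equiv), THF, −78 °C; MeMgBr (1.4 equiv), −78 °C → rt; then 10 (1.0 equiv), −40 → 0 °C; pH 7 buffer
Reagents that add atoms: methylmagnesium bromide, C[Mg]Br
Why: n-BuLi should remove the proton between F and OMOM of 12 (13), warming expels LiF to give aryne 14, MeMgBr adds to it to give 15, and 15 attacks the carbonate C=O of 10, whose tetrahedral magnesium ortho-acid salt opens to the hydroxy ester. The closest known reaction type is the aryne carbomagnesiation and electrophile-trapping sequence used for resorcylates (Grignard reagent, then CO2), here ended by the known acylation of a Grignard reagent by a cyclic carbonate. The side of addition follows from the OMOM group beside the triple bond: it polarises the aryne so that the methyl group enters at the remote aryne carbon and magnesium ends on the carbon next to oxygen, chelated by OMOM, which places CH3 and C(=O)O on neighbouring carbons in the orsellinate pattern. No ring is closed (the temporary dioxolanone is opened) and no stereocentre is formed or touched, because substitution takes place at the carbonyl carbon and C7 and C8 keep their C–O bonds. The step needs chemoselectivity for the carbonate, which is secured because 10 holds no other electrophilic carbonyl (C6 is a ketal, C1 an enol ether, the acrylate is not yet present) and the di-ortho-substituted ester resists a second addition. It also needs the acyl group on the secondary O8: both ring-opened esters interconvert through the same ortho-acid alkoxide, and the hindered aroyl group should settle on the secondary oxygen and leave the tertiary O7–H free.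

Step 11
Reactants: 17 3-(trimethylsilyl)prop-2-ynal; 18 tert-butyl (triphenyl-λ5-phosphanylidene)acetate
Product: 19 tert-butyl (2E)-5-(trimethylsilyl)pent-2-en-4-ynoate
Conditions: CH2Cl2, 0 °C → rt
Reagents that add atoms: none
Why: Wittig olefination with a stabilised ylide should give the (E)-enoate.

Step 12
Reactants: 19 tert-butyl (2E)-5-(trimethylsilyl)pent-2-en-4-ynoate
Product: 20 tert-butyl (2E)-pent-2-en-4-ynoate
Conditions: K2CO3 (cat.), MeOH, 0 °C
Reagents that add atoms: none
Why: Base-catalysed methanolysis of the alkynyl C–Si bond (protodesilylation) frees the terminal alkyne without touching the tert-butyl ester.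

Step 13
Reactants: 16 (1R,6R)-3-bromo-6-hydroxy-5,5-dimethoxy-2-(methoxymethylidene)-6-methylcyclohex-3-en-1-yl 2,4-bis(methoxymethoxy)-6-methylbenzoate; 20 tert-butyl (2E)-pent-2-en-4-ynoate
Product: 21 (1R,6R)-3-[(3E)-5-tert-butoxy-5-oxopent-3-en-1-yn-1-yl]-6-hydroxy-5,5-dimethoxy-2-(methoxymethylidene)-6-methylcyclohex-3-en-1-yl 2,4-bis(methoxymethoxy)-6-methylbenzoate
Conditions: Pd(PPh3)4 (5 mol %), CuI (10 mol %), Et3N (3 equiv), THF, rt → 40 °C
Reagents that add atoms: none
Why: Sonogashira coupling at the vinyl bromide installs C3, C4 and the acrylate side chain; oxidative addition into C–Br should outrun ionisation of the hindered allylic benzoate, whose enol ether alkene binds Pd(0) poorly.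

Step 14
Reactants: 21 (1R,6R)-3-[(3E)-5-tert-butoxy-5-oxopent-3-en-1-yn-1-yl]-6-hydroxy-5,5-dimethoxy-2-(methoxymethylidene)-6-methylcyclohex-3-en-1-yl 2,4-bis(methoxymethoxy)-6-methylbenzoate
Product: 24 tert-butyl (2E)-3-[(7R,8R)-8-{[2,4-bis(methoxymethoxy)-6-methylbenzoyl]oxy}-7-hydroxy-7-methyl-6-oxo-7,8-dihydro-6H-isochromen-3-yl]prop-2-enoate, via methoxymethylene dienone 22 (not isolated), via hydroxymethylene dienone 23 (not isolated)
Conditions: PPTS (0.2 equiv), acetone/H2O (10:1), rt; then Au(OAc)3 (5 mol %), TFA (0.2 equiv), wet ClCH2CH2Cl, rt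
Reagents that add atoms: water, O
Why: Hydrolysis of the doubly allylic ketal unveils the C6 ketone, and the resulting 2-alkynyl (methoxy/hydroxy)methylene dienone should close 6-endo-dig on the gold-activated alkyne with loss of methanol, the cycloisomerisation of o-alkynyl vinylogous acids known from azaphilone chemistry, run under acid so that no vinylogous enolate can expel the C8 ester.

Step 15
Reactants: 24 tert-butyl (2E)-3-[(7R,8R)-8-{[2,4-bis(methoxymethoxy)-6-methylbenzoyl]oxy}-7-hydroxy-7-methyl-6-oxo-7,8-dihydro-6H-isochromen-3-yl]prop-2-enoate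
Product: 25 target
Conditions: TFA/CH2Cl2 (1:2), H2O (5 equiv), 0 °C → rt
Reagents that add atoms: none
Why: Acidolysis cleaves both MOM acetals and the tert-butyl ester in one operation, and the azaphilone core, whose C8 ester is deactivated towards ionisation by the conjugated C6 ketone, should survive.

## Compound list

1 | 4-methoxy-3-methylphenol | COc1ccc(O)cc1C | starting material
2 | 2-bromo-4-methoxy-5-methylphenol | COc1cc(Br)c(O)cc1C | intermediate
3 | 2-bromo-4,4-dimethoxy-5-methylcyclohexa-2,5-dien-1-one | O=C1C(Br)=CC(OC)(OC)C(C)=C1 | intermediate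
4 | (1R)-2-bromo-4,4-dimethoxy-5-methylcyclohexa-2,5-dien-1-ol | O[C@H]1C(Br)=CC(OC)(OC)C(C)=C1 | intermediate
5 | (1R,2R,3R)-4-bromo-6,6-dimethoxy-1-methylcyclohex-4-ene-1,2,3-triol | O[C@@H]1[C@@H](O)[C@@](C)(O)C(OC)(OC)C=C1Br | intermediate
6 | (5R,6S)-2-bromo-5,6-dihydroxy-4,4-dimethoxy-5-methylcyclohex-2-en-1-one | O=C1[C@@H](O)[C@@](C)(O)C(OC)(OC)C=C1Br | intermediate
7 | (5R,6S)-2-bromo-4,4-dimethoxy-5-methyl-5,6-bis(trimethylsilyloxy)cyclohex-2-en-1-one | O=C1[C@@H](O[Si](C)(C)C)[C@@](C)(O[Si](C)(C)C)C(OC)(OC)C=C1Br | intermediate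
8 | (1R,2R)-4-bromo-6,6-dimethoxy-3-(methoxymethylidene)-1-methyl-1,2-bis(trimethylsilyloxy)cyclohex-4-ene (E/Z mixture) | COC=C1[C@@H](O[Si](C)(C)C)[C@@](C)(O[Si](C)(C)C)C(OC)(OC)C=C1Br | intermediate
9 | (1R,2R)-4-bromo-6,6-dimethoxy-3-(methoxymethylidene)-1-methylcyclohex-4-ene-1,2-diol | COC=C1[C@@H](O)[C@@](C)(O)C(OC)(OC)C=C1Br | intermediate
10 | (3aR,7aR)-6-bromo-4,4-dimethoxy-7-(methoxymethylidene)-3a-methyl-3a,4,7,7a-tetrahydro-2H-1,3-benzodioxol-2-one | COC=C1[C@H]2OC(=O)O[C@@]2(C)C(OC)(OC)C=C1Br | intermediate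
11 | 5-fluorobenzene-1,3-diol | Oc1cc(O)cc(F)c1 | starting material
12 | 1-fluoro-3,5-bis(methoxymethoxy)benzene | COCOc1cc(F)cc(OCOC)c1 | intermediate
13 | [2-fluoro-4,6-bis(methoxymethoxy)phenyl]lithium | COCOc1cc(OCOC)c([Li])c(F)c1 | intermediate
14 | 3,5-bis(methoxymethoxy)benzyne | COCOC1=CC(OCOC)=CC#C1 | intermediate
15 | [2,4-bis(methoxymethoxy)-6-methylphenyl]magnesium bromide | Cc1cc(OCOC)cc(OCOC)c1[Mg]Br | intermediate
16 | (1R,6R)-3-bromo-6-hydroxy-5,5-dimethoxy-2-(methoxymethylidene)-6-methylcyclohex-3-en-1-yl 2,4-bis(methoxymethoxy)-6-methylbenzoate | COC=C1[C@@H](OC(=O)c2c(C)cc(OCOC)cc2OCOC)[C@@](C)(O)C(OC)(OC)C=C1Br | intermediate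
17 | 3-(trimethylsilyl)prop-2-ynal | C[Si](C)(C)C#CC=O | starting material
18 | tert-butyl (triphenyl-λ5-phosphanylidene)acetate | CC(C)(C)OC(=O)C=P(c1ccccc1)(c1ccccc1)c1ccccc1 | starting material
19 | tert-butyl (2E)-5-(trimethylsilyl)pent-2-en-4-ynoate | C[Si](C)(C)C#C/C=C/C(=O)OC(C)(C)C | intermediate
20 | tert-butyl (2E)-pent-2-en-4-ynoate | C#C/C=C/C(=O)OC(C)(C)C | intermediate
21 | (1R,6R)-3-[(3E)-5-tert-butoxy-5-oxopent-3-en-1-yn-1-yl]-6-hydroxy-5,5-dimethoxy-2-(methoxymethylidene)-6-methylcyclohex-3-en-1-yl 2,4-bis(methoxymethoxy)-6-methylbenzoate | COC=C1[C@@H](OC(=O)c2c(C)cc(OCOC)cc2OCOC)[C@@](C)(O)C(OC)(OC)C=C1C#C/C=C/C(=O)OC(C)(C)C | intermediate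
22 | (1R,6R)-3-[(3E)-5-tert-butoxy-5-oxopent-3-en-1-yn-1-yl]-6-hydroxy-2-(methoxymethylidene)-6-methyl-5-oxocyclohex-3-en-1-yl 2,4-bis(methoxymethoxy)-6-methylbenzoate | COC=C1[C@@H](OC(=O)c2c(C)cc(OCOC)cc2OCOC)[C@@](C)(O)C(=O)C=C1C#C/C=C/C(=O)OC(C)(C)C | intermediate
23 | (1R,6R)-3-[(3E)-5-tert-butoxy-5-oxopent-3-en-1-yn-1-yl]-6-hydroxy-2-(hydroxymethylidene)-6-methyl-5-oxocyclohex-3-en-1-yl 2,4-bis(methoxymethoxy)-6-methylbenzoate | OC=C1[C@@H](OC(=O)c2c(C)cc(OCOC)cc2OCOC)[C@@](C)(O)C(=O)C=C1C#C/C=C/C(=O)OC(C)(C)C | intermediate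
24 | tert-butyl (2E)-3-[(7R,8R)-8-{[2,4-bis(methoxymethoxy)-6-methylbenzoyl]oxy}-7-hydroxy-7-methyl-6-oxo-7,8-dihydro-6H-isochromen-3-yl]prop-2-enoate | Cc1cc(OCOC)cc(OCOC)c1C(=O)O[C@@H]1C2=COC(/C=C/C(=O)OC(C)(C)C)=CC2=CC(=O)[C@]1(C)O | intermediate
25 | (2E)-3-[(7R,8R)-8-[(2,4-dihydroxy-6-methylbenzoyl)oxy]-7-hydroxy-7-methyl-6-oxo-7,8-dihydro-6H-isochromen-3-yl]prop-2-enoic acid | Cc1cc(O)cc(O)c1C(=O)O[C@@H]1C2=COC(/C=C/C(=O)O)=CC2=CC(=O)[C@]1(C)O | target

## Step count and risks

Total step count: 15. Longest linear sequence: 12 (steps 1–8, 10, 13, 14, 15).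

**Step 10 (key step).** Several processes may spoil it: slow acyl transfer from the di-ortho-substituted aryl Grignard reagent to the carbonate; ring opening toward the tertiary O7 ester without the following 1,2-acyl shift; metalation of 12 between the two OMOM groups, which gives an aryllithium that cannot lose fluoride; or Lewis-acid ionisation of the allylic C8–O bond. The fallback joins the halves through the C–O bond instead. It sets out from 12 and 9: the same aryne/MeMgBr sequence is quenched with CO2 to give 2,4-bis(methoxymethoxy)-6-methylbenzoic acid F1. This is converted with 1-chloro-N,N,2-trimethylprop-1-en-1-amine (neutral conditions that spare the MOM groups) into 2,4-bis(methoxymethoxy)-6-methylbenzoyl chloride F2. F2 acylates the secondary hydroxyl of diol 9 (Et3N, DMAP, CH2Cl2) and comes back to the route at 16.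

**Step 14.** The closure may go 5-exo-dig instead of 6-endo-dig, the C8 aroyloxy group may be lost by vinylogous β-elimination from the hydroxymethylene dienone, or methanol loss may stay incomplete. The fallback is an electrophile-triggered cyclisation. It sets out from 21: only the ketal is hydrolysed (PPTS, wet acetone) and dienone 22 is isolated. Iodine (I2, NaHCO3, MeCN) should then close the pyran 6-endo with demethylation of the oxonium ion, giving tert-butyl (2E)-3-[(7R,8R)-8-{[2,4-bis(methoxymethoxy)-6-methylbenzoyl]oxy}-7-hydroxy-4-iodo-7-methyl-6-oxo-7,8-dihydro-6H-isochromen-3-yl]prop-2-enoate F3. Palladium-catalysed formate reduction (Pd(PPh3)4, HCO2H/Et3N, DMF) removes the iodine and comes back to the route at 24.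

**Step 7.** The basic ylide may enolise the hindered α-silyloxy ketone, which would give low conversion and epimerisation at the carbinol carbon next to C=O. The fallback is a two-stage Horner–Wittig olefination. It sets out from 7: lithiated (methoxymethyl)diphenylphosphine oxide (LDA, THF, −78 °C) adds to the ketone to give (5R,6R)-3-bromo-1-[(diphenylphosphoryl)(methoxy)methyl]-5,5-dimethoxy-6-methyl-2,6-bis(trimethylsilyloxy)cyclohex-3-en-1-ol F4 (diastereomer mixture), which is isolated. KH in THF then eliminates diphenylphosphinate and comes back to the route at 8, and the methanolysis of step 7 gives 9.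

Further compounds
F1 | step 10 | 2,4-bis(methoxymethoxy)-6-methylbenzoic acid | Cc1cc(OCOC)cc(OCOC)c1C(=O)O
F2 | step 10 | 2,4-bis(methoxymethoxy)-6-methylbenzoyl chloride | Cc1cc(OCOC)cc(OCOC)c1C(=O)Cl
F3 | step 14 | tert-butyl (2E)-3-[(7R,8R)-8-{[2,4-bis(methoxymethoxy)-6-methylbenzoyl]oxy}-7-hydroxy-4-iodo-7-methyl-6-oxo-7,8-dihydro-6H-isochromen-3-yl]prop-2-enoate | Cc1cc(OCOC)cc(OCOC)c1C(=O)O[C@@H]1C2=COC(/C=C/C(=O)OC(C)(C)C)=C(I)C2=CC(=O)[C@]1(C)O
F4 | step 7 | (5R,6R)-3-bromo-1-[(diphenylphosphoryl)(methoxy)methyl]-5,5-dimethoxy-6-methyl-2,6-bis(trimethylsilyloxy)cyclohex-3-en-1-ol | COC(C1(O)[C@@H](O[Si](C)(C)C)[C@@](C)(O[Si](C)(C)C)C(OC)(OC)C=C1Br)P(=O)(c1ccccc1)c1ccccc1
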